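## Structural features

Abruquinone B is an isoflavan quinone: a chroman (benzene ring A fused to a dihydropyran) with methoxy groups on C6, C7 and C8, joined through C3 to C1' of a 2,3-dimethoxy-1,4-benzoquinone (ring B, carbonyls at C2' and C5', methoxy groups at C3' and C4'). C3 is the only stereocentre; read from the SMILES string it is (S), and it has no stereogenic neighbour, so its configuration has to come from a reagent or catalyst. Its three carbon substituents are the C2 methylene bound to O1, the C4 methylene bound to ring A, and ring B itself. The quinone is the fragile part: it is electrophilic and reducible, and the hydrogen on C3 can be lost through a quinone methide tautomer under base, which would racemise the compound, so the quinone has to be revealed last. Ring A is a tetra-oxygenated benzene and therefore a latent quinone itself, so the final oxidation must distinguish two rings of nearly the same substitution. Both rings are 6-substituted derivatives of 2,3,4-trimethoxyphenol (ring A as its O-alkyl ether, ring B as its oxidised form), so one bromophenol can serve twice. The real difficulty is the isolated C3 stereocentre between two very electron-rich, ortho-oxygenated arenes. The key step uses the fact that C4 and C3 form a two-carbon unit with ring A on C4 and ring B on C3, while C2 is a one-carbon branch on C3: a vinylboron reagent supplies C4 and C3, and its boron atom holds the place of C2.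

## Logic of the disconnections

**15 to 14.** The two C=O bonds of ring B are traced back to a free C2' hydroxyl and a C5' methoxy group. The cut is made here because a quinone tolerates neither organolithium reagents, carbenoids nor hydrogenation. The gain is that ring B travels through the route as a robust arene. The forward oxidation must touch only the ring with the free phenol and must run without base so that C3 keeps its configuration.

**14 to 13.** The O–H bond of ring B is exchanged for an O–benzyl bond. Benzyl is chosen because it resists t-BuLi at low temperature, the boron chemistry, acid and the Mitsunobu reagents, and leaves under neutral conditions. The forward hydrogenolysis must leave the chroman C–O bonds, neither of which is benzylic, untouched.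

**13 to 12.** The O1–C2 bond of the pyran ring is cut, giving an open-chain phenol and primary alcohol. An ether closure at a primary carbon cannot touch C3, so the ring is exchanged for a 2,3-diarylpropanol at no stereochemical cost. The demand is that only the ring A oxygen is free: a free ring B phenol would close onto C2 to a five-membered dihydrobenzofuran. This is why the two phenols carry orthogonal groups.

**12 to 11.** The ring A O–H bond is traced back to an acetal O–C bond. The acetal survives aryllithium-derived ate complexes, palladium, the carbenoid and alkaline peroxide, and is removed by acid that leaves the benzyl ether alone. The forward solvolysis must not let the released one-carbon unit react with the 2-arylethanol motif.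

**11 to 9 through 10.** The C3–C2 bond is cut and C2 is replaced by boron. A boronate transfers its carbon ligand to a carbenoid carbon with retention, so the carbinol carbon can be added after the stereocentre exists. The gain is a 1,2-diarylethyl boronate with no oxygen on the chain. The demand is ate formation at a crowded secondary benzylic boron and clean single insertion.

**9 to 5, 6 and 7 through 8.** The C4–C4a and C3–C1' bonds are cut in one operation. Both bonds flank the two-carbon unit and can be formed together by a metallate shift on a vinylboron. The gain is the largest of the route: the whole chain between the rings falls back to two aryl bromides and 6. The forward step needs a catalyst that selects the alkene face, a way to keep bromide off palladium, and tolerance of an ortho-alkoxy group on each aryl partner.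

**7 to 4, 4 to 2 and 3, 5 to 2.** The C–Li bond is traced to a C–Br bond and the two O–C bonds to the same bromophenol. The divergence costs one step per ring and gives the orthogonal pair of protecting groups. The exchange must be run cold so that the benzylic protons of the ether are not attacked.

**2 to 1.** The C6–Br bond is cut. The hydroxyl group directs bromination to its only free ortho position, and the gain is a commercial phenol with all four oxygens in place. The demand is regiocontrol against the other free position, C5.

## Other disconnections considered

**Alternative 1:** The cut is C3–C1', with a temporary bond from C4 to the oxygen that later becomes the C2' hydroxyl. In the forward direction 6,7,8-trimethoxy-2H-chromene A1 and 2,3-dimethoxy-1,4-benzoquinone A2 would combine under a chiral tetravalent titanium TADDOLate (from TiCl2(OiPr)2 and TADDOL). C3 of A1 attacks the unsubstituted quinone carbon, the benzylic cation at C4 is captured by the neighbouring carbonyl oxygen, and tautomerisation gives the cis-fused pterocarpan phenol A3. Hydrogenolysis of the benzylic C4–O bond would open A3 to the hydroquinone A4, and a mild oxidant would give 15.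
- In its favour: ring B arrives with the correct oxygenation and almost the correct oxidation level, no protecting group is needed, and the target is about three operations from A1 and A2. On step economy this is clearly better than the nine steps chosen here. On structure it matches the target more directly.
- Against it: the chiral titanium complex is needed in stoichiometric or near-stoichiometric amount. The selectivity model of this reaction class rests on chelation of a 2-alkoxyquinone, whereas in A2 both carbonyls are vinylogous esters and less electrophilic. The stepwise cationic mechanism has to compete with cyclobutane adducts and with electron transfer from the very electron-rich chromene to the quinone. A1 needs two or three steps from 1 and is acid-sensitive.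
- Comparison: both plans set C3 in the bond-forming step, so they are equal on that point. The chosen plan uses a few mol% of a palladium catalyst with a well-defined ligand model and so should be more predictable. If the facial selectivity could be secured, Alternative 1 would be the shorter route.

**Alternative 2:** The cut lies inside ring A (C5–C6, with C8a–C4a formed earlier by carbonyl addition). The chiral 2-bromoalkene A6, which already carries C3, would be lithiated and added to dimethyl squarate A5, and the alkoxide silylated to the cyclobutenone A7. Heating should open A7 by 4π electrocyclic ring opening to a dienylketene, which closes by 6π electrocyclisation (ketene carbon C6 to alkene terminus C5) and tautomerises to the phenol A8. Methylation of the C6 hydroxyl, removal of both silyl groups, Mitsunobu closure, debenzylation and oxidation would follow.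
- In its favour: the key step is thermal, needs no catalyst or ligand tuning and is sterically undemanding, so in predictability of the key step it is the better of the two. It places four different oxygen substituents on ring A without ambiguity and would be the stronger plan for congeners with a free C6 hydroxyl.
- Against it: the ring A pattern is already present in commercial 1, so building the ring from a four-membered precursor buys nothing for this target. The key step forms no bond to C3 and no stereocentre, so A6 needs its own asymmetric synthesis. Two silyl groups and an extra methylation lengthen the route to an estimated fourteen or more steps.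
- Comparison: both plans carry C3 through steps that cannot epimerise it and share the same endgame, so they are equal there. The chosen plan is much shorter and makes the stereocentre and two skeletal bonds in one step.

**Alternative 3:** The cuts are C3–C4 and O1–C2, the latter as an acyl C–O bond. CsF would release an ortho-quinone methide from the silyl ether bromide A9, and the azolium enolate from the arylacetyl imidazole A10 and a chiral triazolium carbene would add to it. This forms C3–C4 and then O1–C2 and closes the pyran ring as the lactone A11. Reduction of A11 with LiAlH4 would give 12 and join the chosen route there.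
- In its favour: the heterocycle and the stereocentre form in one organocatalytic step without a precious metal, and no acetal protecting group is needed on ring A. On these points it is the equal or the better of the chosen plan.
- Against it: C3 in A11 is benzylic and α to an aryl ester carbonyl, so it is acidic and exposed to epimerisation under fluoride and during hydride reduction. A9 is a benzylic bromide on a tri-methoxylated ring and is expected to be labile. Its quinone methide is deactivated by three donors and may dimerise before it is trapped. A9 and A10 each need about three steps, so the total is about eleven.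
- Comparison: the chosen plan keeps C3 away from any carbonyl group until the final quinone and builds both aryl partners from one bromophenol. The alternative has the more convergent ring construction but the more vulnerable stereocentre and no saving in steps.

Key step: step 4

Assumption: the sense of induction of the two MandyPhos antipodes cannot be fixed on paper; the route is written for the antipode that delivers (S)-9, and both antipodes are commercial.

Remark: the structures were checked against the target. Debenzylation and oxidation of the 2-benzyloxy-3,4,5-trimethoxyphenyl ring with loss of the para methoxy group gives exactly the 2,3-dimethoxyquinone. Boron in (S)-9 occupies the position of C2 in (S)-15. No structure needed correction.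

## Route

Step 1
Reactants: 1 2,3,4-trimethoxyphenol
Product: 2 6-bromo-2,3,4-trimethoxyphenol
Conditions: NBS (1.0 equiv), i-Pr2NH (10 mol%), CH2Cl2, 0 °C
Reagents that add atoms: N-bromosuccinimide O=C1CCC(=O)N1Br
Why: Electrophilic aromatic bromination; the hydroxyl is the strongest donor, its para position is blocked, and amine-mediated NBS delivers bromine to the free ortho carbon C6 (also para to the C3 methoxy), while one equivalent at 0 °C limits attack at C5.

Step 2
Reactants: 2 6-bromo-2,3,4-trimethoxyphenol; 3 benzyl bromide
Product: 4 2-(benzyloxy)-1-bromo-3,4,5-trimethoxybenzene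
Conditions: K2CO3, DMF, 60 °C
Reagents that add atoms: none
Why: Williamson ether synthesis; the phenoxide displaces bromide from the benzylic carbon, and the aryl bromide is inert under these conditions.

Step 3
Reactants: 2 6-bromo-2,3,4-trimethoxyphenol
Product: 5 1-bromo-3,4,5-trimethoxy-2-(methoxymethoxy)benzene
Conditions: MOMCl, i-Pr2NEt, CH2Cl2, 0 °C to rt
Reagents that add atoms: chloromethyl methyl ether COCCl
Why: O-alkylation of the phenol with an α-chloro ether (acetal protection); the acetal is orthogonal to the benzyl ether of 4 and stable to all basic and organometallic steps that follow.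

Step 4
Reactants: 4 2-(benzyloxy)-1-bromo-3,4,5-trimethoxybenzene; 6 vinylboronic acid pinacol ester; 5 1-bromo-3,4,5-trimethoxy-2-(methoxymethoxy)benzene
Product: 9 2-{(1S)-1-[2-(benzyloxy)-3,4,5-trimethoxyphenyl]-2-[3,4,5-trimethoxy-2-(methoxymethoxy)phenyl]ethyl}-4,4,5,5-tetramethyl-1,3,2-dioxaborolane, via aryllithium 7 (not isolated), via vinylboron ate complex 8 (not isolated)
Conditions: 4, t-BuLi (2.0 equiv), Et2O, −78 °C; 6, −78 °C to rt; solvent change to THF; 5 (1.1 equiv), Pd(OAc)2 (3 mol%), MandyPhos (bis(4-methoxy-3,5-dimethylphenyl)phosphino type, 3.6 mol%), NaOTf (3 equiv), 60 °C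
Reagents that add atoms: none
Why: Bromine–lithium exchange on 4 gives 7, which adds to the empty orbital on boron of 6 to form the four-coordinate vinylboronate 8. Pd(OAc)2 and the bisphosphine are reduced in the flask to zerovalent palladium, which inserts into the C–Br bond of 5; NaOTf takes up the bromide from the exchange and from 5 as NaBr, so that a cationic aryl complex of divalent palladium is free to bind the vinyl group of 8. Coordination triggers the 1,2-metallate shift: ring B migrates from boron to the α-carbon (C3) anti to palladium while palladium bonds to the β-carbon (C4), and reductive elimination then forms C4–C4a and returns zerovalent palladium. The closest known reaction type is the palladium-catalysed enantioselective conjunctive cross-coupling of vinylboron ate complexes with aryl electrophiles, here with an aryl migrating group and an aryl bromide. No ring is closed. The new stereocentre C3 is controlled by the chiral MandyPhos ligand, which decides the alkene face that palladium occupies during the shift; the ligand antipode is chosen to give (S). The step needs the conjunctive pathway to win over direct Suzuki-type transfer of aryl or vinyl from boron and over β-hydride elimination from the alkylpalladium intermediate; the wide bite angle of the ferrocenyl bisphosphine, the halide-poor medium and the poorly transmetallating pinacol ate complex should secure this. The benzyl and methoxymethyl ethers are inert to the ate complex and to palladium, and the ortho-alkoxy group on each partner is expected to slow the coupling without blocking it.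

Step 5
Reactants: 9 2-{(1S)-1-[2-(benzyloxy)-3,4,5-trimethoxyphenyl]-2-[3,4,5-trimethoxy-2-(methoxymethoxy)phenyl]ethyl}-4,4,5,5-tetramethyl-1,3,2-dioxaborolane
Product: 11 (2S)-2-[2-(benzyloxy)-3,4,5-trimethoxyphenyl]-3-[3,4,5-trimethoxy-2-(methoxymethoxy)phenyl]propan-1-ol, via homologated pinacol boronate 10 (not isolated)
Conditions: BrCH2Cl (3 equiv), n-BuLi (2.5 equiv), THF, −78 °C to rt; then NaOH (aq), H2O2, 0 °C to rt
Reagents that add atoms: bromochloromethane ClCBr; hydrogen peroxide OO
Why: Matteson homologation; chloromethyllithium made in the presence of 9 adds to boron, and the benzylic carbon C3 migrates to the carbenoid carbon with loss of chloride and with retention, so the (S) centre is carried into 10; alkaline peroxide then oxidises the primary C–B bond to the C2 alcohol while both phenols are still protected.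

Step 6
Reactants: 11 (2S)-2-[2-(benzyloxy)-3,4,5-trimethoxyphenyl]-3-[3,4,5-trimethoxy-2-(methoxymethoxy)phenyl]propan-1-ol
Product: 12 6-{(2S)-2-[2-(benzyloxy)-3,4,5-trimethoxyphenyl]-3-hydroxypropyl}-2,3,4-trimethoxyphenol
Conditions: HCl (conc., 5 equiv), MeOH, 45 °C
Reagents that add atoms: none
Why: Acid-catalysed acetal solvolysis; methanol as solvent traps the one-carbon unit as dimethoxymethane so that it cannot cyclise onto the 2-arylethanol (oxa-Pictet–Spengler), and the benzyl ether and the stereocentre are unaffected.

Step 7
Reactants: 12 6-{(2S)-2-[2-(benzyloxy)-3,4,5-trimethoxyphenyl]-3-hydroxypropyl}-2,3,4-trimethoxyphenol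
Product: 13 (3S)-3-[2-(benzyloxy)-3,4,5-trimethoxyphenyl]-6,7,8-trimethoxy-3,4-dihydro-2H-chromene
Conditions: PPh3, DIAD, THF, 0 °C to rt
Reagents that add atoms: none
Why: Intramolecular Mitsunobu etherification; the ring A phenoxide displaces the activated primary oxygen at C2 (6-exo-tet) to form O1–C2 without touching C3, and the benzyl group on the ring B oxygen excludes the competing five-membered closure.

Step 8
Reactants: 13 (3S)-3-[2-(benzyloxy)-3,4,5-trimethoxyphenyl]-6,7,8-trimethoxy-3,4-dihydro-2H-chromene
Product: 14 2,3,4-trimethoxy-6-[(3S)-6,7,8-trimethoxy-3,4-dihydro-2H-chromen-3-yl]phenol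
Conditions: H2 (1 atm), 10% Pd/C, EtOAc–EtOH, rt
Reagents that add atoms: none
Why: Catalytic hydrogenolysis of the benzyl ether; the chroman C–O bonds are not benzylic and the methoxy groups and the C3–H bond are inert under these neutral conditions.

Step 9
Reactants: 14 2,3,4-trimethoxy-6-[(3S)-6,7,8-trimethoxy-3,4-dihydro-2H-chromen-3-yl]phenol
Product: 15 abruquinone B, 2,3-dimethoxy-5-[(3S)-6,7,8-trimethoxy-3,4-dihydro-2H-chromen-3-yl]cyclohexa-2,5-diene-1,4-dione
Conditions: PhI(OAc)2 (1.1 equiv), MeCN–H2O (2:1), 0 °C
Reagents that add atoms: water O
Why: Oxidative demethylation of a para-methoxyphenol with a trivalent iodine reagent; the phenol binds iodine, water attacks the para carbon C5' and the hemiketal loses methanol to give the para-quinone, while ring A has no free hydroxyl and is not oxidised, and the base-free medium avoids quinone methide tautomerisation at C3.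

## Compound list

1 | 2,3,4-trimethoxyphenol | COc1ccc(O)c(OC)c1OC | starting material
2 | 6-bromo-2,3,4-trimethoxyphenol | COc1cc(Br)c(O)c(OC)c1OC | intermediate
3 | benzyl bromide | BrCc1ccccc1 | starting material
4 | 2-(benzyloxy)-1-bromo-3,4,5-trimethoxybenzene | COc1cc(Br)c(OCc2ccccc2)c(OC)c1OC | intermediate
5 | 1-bromo-3,4,5-trimethoxy-2-(methoxymethoxy)benzene | COCOc1c(Br)cc(OC)c(OC)c1OC | intermediate
6 | vinylboronic acid pinacol ester | C=CB1OC(C)(C)C(C)(C)O1 | starting material
7 | [2-(benzyloxy)-3,4,5-trimethoxyphenyl]lithium | [Li]c1cc(OC)c(OC)c(OC)c1OCc1ccccc1 | intermediate (not isolated)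
8 | lithium [2-(benzyloxy)-3,4,5-trimethoxyphenyl](ethenyl)(pinacolato)borate | [Li+].C=C[B-]1(OC(C)(C)C(C)(C)O1)c1cc(OC)c(OC)c(OC)c1OCc1ccccc1 | intermediate (not isolated)
9 | 2-{(1S)-1-[2-(benzyloxy)-3,4,5-trimethoxyphenyl]-2-[3,4,5-trimethoxy-2-(methoxymethoxy)phenyl]ethyl}-4,4,5,5-tetramethyl-1,3,2-dioxaborolane | COc1cc([C@H](Cc2cc(OC)c(OC)c(OC)c2OCOC)B2OC(C)(C)C(C)(C)O2)c(OCc2ccccc2)c(OC)c1OC | intermediate
10 | 2-{(2S)-2-[2-(benzyloxy)-3,4,5-trimethoxyphenyl]-3-[3,4,5-trimethoxy-2-(methoxymethoxy)phenyl]propyl}-4,4,5,5-tetramethyl-1,3,2-dioxaborolane | COc1cc([C@H](Cc2cc(OC)c(OC)c(OC)c2OCOC)CB2OC(C)(C)C(C)(C)O2)c(OCc2ccccc2)c(OC)c1OC | intermediate (not isolated)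
11 | (2S)-2-[2-(benzyloxy)-3,4,5-trimethoxyphenyl]-3-[3,4,5-trimethoxy-2-(methoxymethoxy)phenyl]propan-1-ol | COc1cc([C@H](Cc2cc(OC)c(OC)c(OC)c2OCOC)CO)c(OCc2ccccc2)c(OC)c1OC | intermediate
12 | 6-{(2S)-2-[2-(benzyloxy)-3,4,5-trimethoxyphenyl]-3-hydroxypropyl}-2,3,4-trimethoxyphenol | COc1cc([C@H](Cc2cc(OC)c(OC)c(OC)c2O)CO)c(OCc2ccccc2)c(OC)c1OC | intermediate
13 | (3S)-3-[2-(benzyloxy)-3,4,5-trimethoxyphenyl]-6,7,8-trimethoxy-3,4-dihydro-2H-chromene | COc1cc([C@H]2COc3c(cc(OC)c(OC)c3OC)C2)c(OCc2ccccc2)c(OC)c1OC | intermediate
14 | 2,3,4-trimethoxy-6-[(3S)-6,7,8-trimethoxy-3,4-dihydro-2H-chromen-3-yl]phenol | COc1cc([C@H]2COc3c(cc(OC)c(OC)c3OC)C2)c(O)c(OC)c1OC | intermediate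
15 | abruquinone B, 2,3-dimethoxy-5-[(3S)-6,7,8-trimethoxy-3,4-dihydro-2H-chromen-3-yl]cyclohexa-2,5-diene-1,4-dione | COC1=C(OC)C(=O)C([C@H]2COc3c(cc(OC)c(OC)c3OC)C2)=CC1=O | target

## Step count and least certain steps

Total step count: 9. Longest linear sequence: 8 (steps 1, 2, 4, 5, 6, 7, 8, 9; step 3 is the one-step branch to 5).

**Step 4 (key step).** Both aryl partners carry an ortho-alkoxy group and 5 is electron-rich, so oxidative addition may be slow. Residual bromide may compete with the vinylboronate for the cationic palladium centre, which would divert the reaction to direct Suzuki-type transfer or leave 8 to decompose. The crowded environment may also erode the facial selectivity of the metallate shift. Fallback, which separates C–B from C–C bond formation: setting out from 4, Suzuki–Miyaura vinylation with 6 (PdCl2(dppf), K2CO3, dioxane–H2O) should give the styrene 2-(benzyloxy)-1-ethenyl-3,4,5-trimethoxybenzene F1. Enantioselective platinum-catalysed diboration of F1 (Pt(dba)3, a TADDOL-derived phosphonite, B2pin2) should give the bis(boronate) 2,2'-{(1S)-1-[2-(benzyloxy)-3,4,5-trimethoxyphenyl]ethane-1,2-diyl}bis(4,4,5,5-tetramethyl-1,3,2-dioxaborolane) F2. Regioselective Suzuki–Miyaura coupling of the primary C–B bond of F2 with 5 (Pd(OAc)2, RuPhos, KOH, THF–H2O) would come back to the route at 9.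

**Step 5.** Ate formation at the hindered benzylic boron may be slower than decomposition of the carbenoid. In that case unreacted 9 would be oxidised to the secondary alcohol, or a second insertion could occur. Fallback, which replaces the carbenoid by a stable nucleophile: setting out from 9, Zweifel olefination (vinylmagnesium bromide, THF; then I2, NaOMe, MeOH, −78 °C to rt) should give, with retention, the alkene 2-(benzyloxy)-3,4,5-trimethoxy-1-{(2R)-1-[3,4,5-trimethoxy-2-(methoxymethoxy)phenyl]but-3-en-2-yl}benzene F3 (the descriptor changes by priority only). Oxidative cleavage (OsO4 cat., NaIO4, 2,6-lutidine, dioxane–H2O) would give the aldehyde (2S)-2-[2-(benzyloxy)-3,4,5-trimethoxyphenyl]-3-[3,4,5-trimethoxy-2-(methoxymethoxy)phenyl]propanal F4. F4 would be reduced at once with NaBH4, because an α-aryl aldehyde can epimerise, and this comes back to the route at 11.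

**Step 1.** Bromination may also occur at C5 (ortho to the C4 methoxy), or twice, because the ring has two free activated positions. Fallback, which replaces electrophilic substitution by directed metalation: setting out from 1, protection (MOMCl, i-Pr2NEt) gives 1,2,3-trimethoxy-4-(methoxymethoxy)benzene F5. Ortho-lithiation next to the acetal (n-BuLi, TMEDA, THF, 0 °C), the only free position beside the stronger directing group, and quenching with 1,2-dibromotetrachloroethane would come back to the route at 5. Part of 5 would be treated with HCl in MeOH to supply 2 for step 2.

**Step 9.** Water may attack the ortho carbon that bears the C3' methoxy group instead of the para carbon, leading toward an ortho-quinone, or water may add to the product quinone. Fallback, which divides the oxidation into two stages: setting out from 14, PhI(OAc)2 in MeOH at 0 °C should give the isolable quinone monoketal 2,3,4,4-tetramethoxy-6-[(3S)-6,7,8-trimethoxy-3,4-dihydro-2H-chromen-3-yl]cyclohexa-2,5-dien-1-one F6. Mild hydrolysis (oxalic acid, THF–H2O) would come back to the route at 15.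

## Further compounds

F1 | step 4 | 2-(benzyloxy)-1-ethenyl-3,4,5-trimethoxybenzene | COc1cc(C=C)c(OCc2ccccc2)c(OC)c1OC
F2 | step 4 | 2,2'-{(1S)-1-[2-(benzyloxy)-3,4,5-trimethoxyphenyl]ethane-1,2-diyl}bis(4,4,5,5-tetramethyl-1,3,2-dioxaborolane) | COc1cc([C@H](CB2OC(C)(C)C(C)(C)O2)B2OC(C)(C)C(C)(C)O2)c(OCc2ccccc2)c(OC)c1OC
F3 | step 5 | 2-(benzyloxy)-3,4,5-trimethoxy-1-{(2R)-1-[3,4,5-trimethoxy-2-(methoxymethoxy)phenyl]but-3-en-2-yl}benzene | COc1cc([C@H](Cc2cc(OC)c(OC)c(OC)c2OCOC)C=C)c(OCc2ccccc2)c(OC)c1OC
F4 | step 5 | (2S)-2-[2-(benzyloxy)-3,4,5-trimethoxyphenyl]-3-[3,4,5-trimethoxy-2-(methoxymethoxy)phenyl]propanal | COc1cc([C@H](Cc2cc(OC)c(OC)c(OC)c2OCOC)C=O)c(OCc2ccccc2)c(OC)c1OC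
F5 | step 1 | 1,2,3-trimethoxy-4-(methoxymethoxy)benzene | COCOc1ccc(OC)c(OC)c1OC
F6 | step 9 | 2,3,4,4-tetramethoxy-6-[(3S)-6,7,8-trimethoxy-3,4-dihydro-2H-chromen-3-yl]cyclohexa-2,5-dien-1-one | COC1=C(OC)C(OC)(OC)C=C([C@H]2COc3c(cc(OC)c(OC)c3OC)C2)C1=O
A1 | alternative 1 | 6,7,8-trimethoxy-2H-chromene | COc1cc2C=CCOc2c(OC)c1OC
A2 | alternative 1 | 2,3-dimethoxy-1,4-benzoquinone | COC1=C(OC)C(=O)C=CC1=O
A3 | alternative 1 | cis-2,3,4,9,10-pentamethoxypterocarpan-8-ol (6a configured as C3 of the target) | Oc1cc2c(c(OC)c1OC)O[C@H]3[C@@H]2COc2c3cc(OC)c(OC)c2OC
A4 | alternative 1 | 2,3-dimethoxy-5-[(3S)-6,7,8-trimethoxy-3,4-dihydro-2H-chromen-3-yl]benzene-1,4-diol | COc1c(O)cc([C@H]2COc3c(cc(OC)c(OC)c3OC)C2)c(O)c1OC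
A5 | alternative 2 | dimethyl squarate (3,4-dimethoxycyclobut-3-ene-1,2-dione) | COC1=C(OC)C(=O)C1=O
A6 | alternative 2 | {[(2S)-2-[2-(benzyloxy)-3,4,5-trimethoxyphenyl]-4-bromopent-4-en-1-yl]oxy}(tert-butyl)dimethylsilane | C=C(Br)C[C@H](CO[Si](C)(C)C(C)(C)C)c1cc(OC)c(OC)c(OC)c1OCc1ccccc1
A7 | alternative 2 | 4-{(4S)-4-[2-(benzyloxy)-3,4,5-trimethoxyphenyl]-5-(tert-butyldimethylsilyloxy)pent-1-en-2-yl}-4-(tert-butyldimethylsilyloxy)-2,3-dimethoxycyclobut-2-en-1-one | COC1=C(OC)C(O[Si](C)(C)C(C)(C)C)(C(=C)C[C@H](CO[Si](C)(C)C(C)(C)C)c2cc(OC)c(OC)c(OC)c2OCc2ccccc2)C1=O
A8 | alternative 2 | 5-[(2S)-2-(2-benzyloxy-3,4,5-trimethoxyphenyl)-3-(tert-butyldimethylsilyloxy)propyl]-4-(tert-butyldimethylsilyloxy)-2,3-dimethoxyphenol | COc1c(O)cc(C[C@H](CO[Si](C)(C)C(C)(C)C)c2cc(OC)c(OC)c(OC)c2OCc2ccccc2)c(O[Si](C)(C)C(C)(C)C)c1OC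
A9 | alternative 3 | [6-(bromomethyl)-2,3,4-trimethoxyphenoxy](tert-butyl)dimethylsilane | COc1cc(CBr)c(O[Si](C)(C)C(C)(C)C)c(OC)c1OC
A10 | alternative 3 | 2-[2-(benzyloxy)-3,4,5-trimethoxyphenyl]-1-(1H-imidazol-1-yl)ethan-1-one | COc1cc(CC(=O)n2ccnc2)c(OCc2ccccc2)c(OC)c1OC
A11 | alternative 3 | 3-(2-benzyloxy-3,4,5-trimethoxyphenyl)-6,7,8-trimethoxychroman-2-one (C3 placed as in the target) | COc1cc([C@@H]2Cc3cc(OC)c(OC)c(OC)c3OC2=O)c(OCc2ccccc2)c(OC)c1OC
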